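Readings and results stem from a simulated flask from invented constants.

If the flask was going to stop short, I wanted its end state first and its pace second.

all flasks: initiator 1 mol%
- ash: free monomer 20 mM (fed, over 30 s); transfer agent 4 mM; run made earlier; the fed solution adds 0.10 times the starting volume
- larch: free monomer 20 mM (fed, over 30 s); transfer agent 9 mM; run made earlier; the fed solution adds 0.10 times the starting volume
- birch: free monomer 40 mM (fed, over 30 s); transfer agent 6 mM; run made earlier; the fed solution adds 0.10 times the starting volume
- flask: free monomer 20 mM (fed, over 30 s); transfer agent 6.00 mM; the fed solution adds 0.10 times the starting volume; time 50 min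

| run | time / min | monomer in chains / % | free monomer / % |
|---|---|---|---|
| ash | 3.00 | 18.5 | 80.7 |
| ash | 10.0 | 43.5 | 59.2 |
| ash | 15.0 | 50.3 | 49.1 |
| ash | 25.0 | 58.7 | 41.7 |
| ash | 40.0 | 61.9 | 39.8 |
| ash | 50.0 | 61.1 | 38.4 |
| ash | 60.0 | 62.1 | 36.9 |
| larch | 8.00 | 34.5 | 64.3 |
| larch | 15.0 | 44.8 | 52.2 |
| larch | 25.0 | 51.1 | 49.6 |
| larch | 30.0 | 52.9 | 46.9 |
| larch | 40.0 | 53.5 | 45.0 |
| larch | 50.0 | 54.2 | 45.5 |
| larch | 60.0 | 54.2 | 44.1 |
| birch | 5.00 | 47.0 | 54.4 |
| birch | 15.0 | 73.5 | 27.6 |
| birch | 30.0 | 83.4 | 19.2 |
| birch | 40.0 | 84.3 | 16.5 |
| birch | 60.0 | 80.9 | 14.6 |

(scatter of a reading: 1 percentage point)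

- charges are per starting volume, the dose included; the dosed solution carries all of it
- the average divides the monomer in chains by the number of chains begun, living and dead together
- what was read earlier has a scatter of 1 percentage point, one standard deviation
- the earlier runs do not show the number of chains; that part of a forecast is a guess

- average number of monomer units in a chain (chains begun, living or dead) at 50 min
- part of the free monomer that has reacted at 50 min

The ash and larch runs both levelled off with free monomer left. For each I took the natural log of the charge over what had not reacted. Read from the monomer in chains at 50 min, that log was 0.944 for ash and 0.781 for larch.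

More transfer agent gave a smaller log, so I took a transfer step to end a chain and begin none. I assumed the inverse of this log to be straight in [transfer agent], and the log itself to grow in step with the initiator charge. At 6.00 mM that gave 0.871. I called this the reach: the number of e-foldings of free monomer that the charged initiator can pay for before its chains stop growing.

So I expected 58.2% reacted in the flask. The birch run tested whether one number was enough. It had the same transfer agent but twice the free monomer, and with it twice the initiator charge. If the reach grew in step with that charge, birch would give 82.5%. The birch chain readings of 84.3% at 40.0 min and 80.9% at 60.0 min lay on either side of that.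

If each initiator began one chain, I reckoned an average of 58.2 units per chain in the flask. The earlier runs do not show the number of chains, so this was a guess.

The forecast said 59% and a dp of 4, far below mine, holding that “the chain count depends on transfer”.

The simulation gave 59.1% reacted and a dp of 59.1.

    living end → dead end (k = 0.00110 s⁻¹)
    living end + transfer agent → dead chain (kL = 0.0780 L mol⁻¹ s⁻¹)
    free monomer + living end → monomer in chains + living end, rate k3*[living end]*[free monomer] (k = 7.50 L mol⁻¹ s⁻¹)
    free monomer + initiator → living end + monomer in chains (k = 2.90 L mol⁻¹ s⁻¹)

Had the flask come to rest? At 50.0 min it held 0% of its initiator and 0.00198 mM of living end. Decay to dead end alone gives the living end a half-life of 11 min, shorter than the 50 min of the run. The neighbour flask read at 20 min stood at 86.3% of my reach, and the flask at 50 min stood at 103%. Left until 500 min, the flask showed 59.5% reacted, a dp of 59.5, and 0 mM of living end.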